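## Retrosynthetic overview

1. Ring C is made last: target 27 ⇐ 12‑O‑tert‑butyl quinone 24 ⇐ Moore ring expansion of dienyl hydroxycyclobutenone 21 ⇐ dienyl triflate 16 + squarate‑derived dione 20 (C9–C11 bond).
2. Ring A: 16 ⇐ intramolecular lactone‑enolate alkylation (C3–C4 bond) of bicyclic lactone 15; this fixes C4.
3. Lactone: 15 ⇐ reduction/re‑oxidation (transposition) of "iso‑lactone" 12; quaternary C10 ⇐ ring‑fusion alkylation of β‑keto lactone 8.
4. C5: 8 ⇐ enamine‑catalysed Michael addition of propanal to alkylidene β‑keto ester 4 (ring B comes from cyclohexanone ester 1).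
5. Ring order: B (from 1) → lactone ring → A → C.

Assumption: abietane numbering (C1–C20, as in the target) is used for locants in all intermediates; 1 is the commercial racemate, whose labile stereocentre is destroyed in step 1.

## Route

Step 1
Reactants: 1 methyl 2-oxocyclohexane-1-carboxylate
Product: 4 methyl 6-oxocyclohex-1-ene-1-carboxylate, via selenide 2 (not isolated), via selenoxide 3 (not isolated)
Conditions: PhSeCl, pyridine, CH2Cl2, 0 °C; then 30% H2O2, 0 to 25 °C
Reagents that add atoms: none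
Why: Reich α‑selenenylation of the β‑keto ester followed by oxidation and selenoxide syn‑elimination gives the doubly activated alkylidene β‑keto ester and removes the only (labile) stereocentre of 1.

Step 2
Reactants: 4 methyl 6-oxocyclohex-1-ene-1-carboxylate; 5 propanal
Product: 8 (4S,4aS)-4-methyl-3,4,4a,5,6,7-hexahydro-1H-isochromene-1,8(8aH)-dione, via Michael adduct aldehyde 6 (not isolated), via hydroxy ester 7 (not isolated)
Conditions: (R)-2-[diphenyl(trimethylsilyloxy)methyl]pyrrolidine (10 mol%), PhCO2H (10 mol%), toluene, 0 °C; then NaBH4, MeOH, −40 °C; then DBU (10 mol%), toluene, 40 °C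
Reagents that add atoms: none
Why: Enamine‑catalysed Michael addition of the Hayashi–Jørgensen type, in which the (R)‑catalyst's enamine of propanal attacks the Re face of C5 of the highly electrophilic acceptor (same topicity as in its nitroalkene and alkylidene malonate additions), sets C5 (and C4, erased later), after which NaBH4 reduces only the aldehyde (the β‑keto ester is protected as its enolate) and DBU‑promoted transesterification closes the β‑keto δ‑lactone.

Step 3
Reactants: 8 (4S,4aS)-4-methyl-hexahydro-1H-isochromene-1,8(8aH)-dione; 9 1-chloro-3-iodopropane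
Product: 10 (4S,4aS,8aR)-8a-(3-chloropropyl)-4-methyl-3,4,4a,5,6,7-hexahydro-1H-isochromene-1,8(8aH)-dione
Conditions: K2CO3, acetone, 40 °C
Reagents that add atoms: none
Why: C‑alkylation of the stabilised β‑keto lactone enolate by the iodide end of 9, with the electrophile entering the ring‑fusion enolate on the face of the axial C5–H, gives the cis‑fused product in which the new quaternary C10 carries the chain anti to C4 (substrate control from C5).

Step 4
Reactants: 10 keto lactone with the C10 chloropropyl chain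
Product: 11 (4S,4aS,8aR)-8a-(3-chloropropyl)-4-methyl-3,4,4a,5-tetrahydro-1H-isochromene-1,8(8aH)-dione
Conditions: IBX (2-iodoxybenzoic acid, 2 equiv), DMSO–fluorobenzene, 75 °C
Reagents that add atoms: none
Why: IBX (Nicolaou) dehydrogenation of the ketone through its only possible enol (towards C8) gives the C7=C8 enone that later supplies the 6,7‑alkene.

Step 5
Reactants: 11 enone lactone
Product: 12 (4S,4aS,8aR)-8a-(3-chloropropyl)-4-methyl-1-oxo-3,4,4a,8a-tetrahydro-1H-isochromen-8-yl trifluoromethanesulfonate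
Conditions: KN(SiMe3)2, THF, −78 °C; then PhNTf2, −78 to 0 °C
Reagents that add atoms: N-phenylbis(trifluoromethanesulfonimide), O=S(=O)(N(c1ccccc1)S(=O)(=O)C(F)(F)F)C(F)(F)F
Why: Because C10 is quaternary the base can only remove the γ‑proton at C6, and O‑triflation of the extended dienolate (enol triflate formation) masks the ketone as a 2‑triflyloxy‑1,3‑diene that already holds the C6=C7 bond.

Step 6
Reactants: 12 dienyl triflate iso-lactone
Product: 13 (5S,6S)-6-(3-chloropropyl)-6-(hydroxymethyl)-5-[(2S)-1-hydroxypropan-2-yl]cyclohexa-1,3-dien-1-yl trifluoromethanesulfonate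
Conditions: i-Bu2AlH (4 equiv), CH2Cl2, −78 to 0 °C; Rochelle salt work-up
Reagents that add atoms: none
Why: Lactone reduction by i‑Bu2AlH gives the 1,5‑diol while the dienyl triflate and the alkyl chloride are inert.

Step 7
Reactants: 13 diol
Product: 15 (4S,4aS,8aS)-8a-(3-chloropropyl)-4-methyl-3-oxo-3,4,4a,8a-tetrahydro-1H-isochromen-8-yl trifluoromethanesulfonate, via lactol 14 (not isolated)
Conditions: TEMPO (10 mol%), PhI(OAc)2 (2.5 equiv), CH2Cl2, 25 °C
Reagents that add atoms: none
Why: TEMPO/PhI(OAc)2 oxidative lactonisation, in which the oxoammonium oxidant takes the less hindered β‑branched C19 alcohol before the neopentyl C20 alcohol, the hydroxy aldehyde closes to lactol 14, and this is oxidised to the lactone with the carbonyl now on C19.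

Step 8
Reactants: 15 bicyclic lactone with C19 carbonyl
Product: 16 (1S,6R,7S)-7-methyl-8-oxo-9-oxatricyclo[5.3.3.0(1,6)]trideca-2,4-dien-2-yl trifluoromethanesulfonate
Conditions: LiN(i-Pr)2 (1.1 equiv), THF–DMPU, −78 to 0 °C
Reagents that add atoms: none
Why: Intramolecular alkylation of the lactone enolate (6‑exo‑tet), in which the chloropropyl chain on C10 can reach C4 only on its own face, closes ring A as a 3‑oxabicyclo[3.3.1]nonanone and fixes C4 (methyl equatorial, carbonyl bridge axial) whatever the C4 ratio of 15.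

Step 9
Reactants: 17 3,4-di-tert-butoxycyclobut-3-ene-1,2-dione; 18 isopropyllithium
Product: 20 3-tert-butoxy-4-isopropylcyclobut-3-ene-1,2-dione, via hydroxycyclobutenone 19 (not isolated)
Conditions: THF, −78 °C; then (CF3CO)2O, −78 to 0 °C; aq. NaHCO3
Reagents that add atoms: none
Why: Moore–Liebeskind squarate chemistry, in which 1,2‑addition of the organolithium is followed by trifluoroacetylation and loss of tert‑butyl trifluoroacetate (vinylogous ester cleavage) to unveil the 3‑alkoxy‑4‑alkylcyclobutenedione.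

Step 10
Reactants: 16 tricyclic lactone dienyl triflate; 20 3-tert-butoxy-4-isopropylcyclobut-3-ene-1,2-dione
Product: 21 3-tert-butoxy-4-hydroxy-2-isopropyl-4-[(1R,6R,7S)-7-methyl-8-oxo-9-oxatricyclo[5.3.3.0(1,6)]trideca-2,4-dien-2-yl]cyclobut-2-en-1-one
Conditions: CrCl2 (4 equiv), NiCl2 (2 mol%), 20 (2 equiv), DMF–THF, 25 °C
Reagents that add atoms: none
Why: Proposed new method: zerovalent nickel generated from NiCl2 and CrCl2 inserts into the dienyl C–OTf bond, transmetalation gives a dienyl chromium species (trivalent chromium) that should add 1,2 to the strained, non‑vinylogous ketone of 20 (the carbonyl next to C–Ot‑Bu, the site organolithiums choose) while leaving the hindered lactone and the vinylogous ester carbonyl untouched, forming the C9–C11 bond; the closest known reactions are the Nozaki–Hiyama–Kishi coupling of alkenyl triflates with aldehydes and the addition of alkenyllithiums to squarate‑derived diones.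

Step 11
Reactants: 21 dienyl hydroxycyclobutenone
Product: 24 (4S,5R,10R)-12-tert-butoxy-11,14-dioxoabieta-6,8,12-trien-19,20-olide, via dienylketene 22 (not isolated), via hydroquinone 23 (not isolated)
Conditions: toluene (degassed), 110 °C; then Ag2O, Et2O, 25 °C
Reagents that add atoms: none
Why: Moore rearrangement, in which thermal 4π‑electrocyclic ring opening gives dienylketene 22, 6π‑electrocyclisation onto C8 and tautomerisation give hydroquinone 23 with the substitution pattern fixed by step 10, and Ag2O then oxidises it to the quinone.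

Step 12
Reactants: 24 12-O-tert-butyl quinone lactone; 25 acetic anhydride
Product: 27 (4S,5R,10R)-12-acetoxy-11,14-dioxoabieta-6,8,12-trien-19,20-olide (CNP0596241.1), via hydroxyquinone 26 (not isolated)
Conditions: CF3CO2H, CH2Cl2, 0 °C; evaporate; then Ac2O, pyridine, DMAP (cat.), CH2Cl2, 0 °C
Reagents that add atoms: none
Why: Acidolysis of the tert‑butyl vinylogous ester (loss of 2‑methylpropene) frees the acidic 2‑hydroxyquinone, which is O‑acetylated under standard acylation conditions without touching the lactone or the stereocentres.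

## Compound list

1 | methyl 2-oxocyclohexane-1-carboxylate (racemate, labile stereocentre) | COC(=O)C1CCCCC1=O | starting material
2 | methyl 2-oxo-1-(phenylselanyl)cyclohexane-1-carboxylate (racemic) | COC(=O)C1([Se]c2ccccc2)CCCCC1=O | intermediate
3 | methyl 2-oxo-1-(phenylseleninyl)cyclohexane-1-carboxylate (racemic) | COC(=O)C1([Se](=O)c2ccccc2)CCCCC1=O | intermediate
4 | methyl 6-oxocyclohex-1-ene-1-carboxylate | COC(=O)C1=CCCCC1=O | intermediate
5 | propanal | CCC=O | starting material
6 | methyl (6S)-2-oxo-6-[(2S)-1-oxopropan-2-yl]cyclohexane-1-carboxylate (C1 epimerisable, largely enol) | O=C[C@@H](C)[C@H]1C(C(=O)OC)C(=O)CCC1 | intermediate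
7 | methyl (6S)-6-[(2S)-1-hydroxypropan-2-yl]-2-oxocyclohexane-1-carboxylate | OC[C@@H](C)[C@H]1C(C(=O)OC)C(=O)CCC1 | intermediate
8 | (4S,4aS)-4-methyl-3,4,4a,5,6,7-hexahydro-1H-isochromene-1,8(8aH)-dione (C8a epimerisable, largely enol; C4 shown as major epimer) | O=C1OC[C@@H](C)[C@@H]2CCCC(=O)C12 | intermediate
9 | 1-chloro-3-iodopropane | ClCCCI | starting material
10 | (4S,4aS,8aR)-8a-(3-chloropropyl)-4-methyl-3,4,4a,5,6,7-hexahydro-1H-isochromene-1,8(8aH)-dione (cis-fused; chain cis to H5) | O=C1OC[C@@H](C)[C@@H]2CCCC(=O)[C@]12CCCCl | intermediate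
11 | (4S,4aS,8aR)-8a-(3-chloropropyl)-4-methyl-3,4,4a,5-tetrahydro-1H-isochromene-1,8(8aH)-dione | O=C1OC[C@@H](C)[C@@H]2CC=CC(=O)[C@]12CCCCl | intermediate
12 | (4S,4aS,8aR)-8a-(3-chloropropyl)-4-methyl-1-oxo-3,4,4a,8a-tetrahydro-1H-isochromen-8-yl trifluoromethanesulfonate | O=C1OC[C@@H](C)[C@@H]2C=CC=C(OS(=O)(=O)C(F)(F)F)[C@]12CCCCl | intermediate
13 | (5S,6S)-6-(3-chloropropyl)-6-(hydroxymethyl)-5-[(2S)-1-hydroxypropan-2-yl]cyclohexa-1,3-dien-1-yl trifluoromethanesulfonate | OC[C@@H](C)[C@@H]1C=CC=C(OS(=O)(=O)C(F)(F)F)[C@@]1(CO)CCCCl | intermediate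
14 | (4S,4aS,8aS)-8a-(3-chloropropyl)-3-hydroxy-4-methyl-3,4,4a,8a-tetrahydro-1H-isochromen-8-yl trifluoromethanesulfonate (lactol, C3 epimers) | ClCCC[C@@]12COC(O)[C@@H](C)[C@@H]1C=CC=C2OS(=O)(=O)C(F)(F)F | intermediate
15 | (4S,4aS,8aS)-8a-(3-chloropropyl)-4-methyl-3-oxo-3,4,4a,8a-tetrahydro-1H-isochromen-8-yl trifluoromethanesulfonate (C4 epimers converge in step 8) | ClCCC[C@@]12COC(=O)[C@@H](C)[C@@H]1C=CC=C2OS(=O)(=O)C(F)(F)F | intermediate
16 | (1S,6R,7S)-7-methyl-8-oxo-9-oxatricyclo[5.3.3.0(1,6)]trideca-2,4-dien-2-yl trifluoromethanesulfonate (rings A and B with the 19,20-lactone; abietane 4S,5R,10S; C6=C7 and C8=C9; OTf on C9) | C1=C(OS(=O)(=O)C(F)(F)F)[C@]23CCC[C@](C)(C(=O)OC2)[C@@H]3C=C1 | intermediate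
17 | 3,4-di-tert-butoxycyclobut-3-ene-1,2-dione (di-tert-butyl squarate) | CC(C)(C)OC1=C(OC(C)(C)C)C(=O)C1=O | starting material
18 | isopropyllithium | [Li]C(C)C | starting material
19 | 2,3-di-tert-butoxy-4-hydroxy-4-isopropylcyclobut-2-en-1-one (as its lithium alkoxide) | CC(C)C1(O)C(OC(C)(C)C)=C(OC(C)(C)C)C1=O | intermediate
20 | 3-tert-butoxy-4-isopropylcyclobut-3-ene-1,2-dione | CC(C)C1=C(OC(C)(C)C)C(=O)C1=O | intermediate
21 | 3-tert-butoxy-4-hydroxy-2-isopropyl-4-[(1R,6R,7S)-7-methyl-8-oxo-9-oxatricyclo[5.3.3.0(1,6)]trideca-2,4-dien-2-yl]cyclobut-2-en-1-one (carbinol epimers) | C1=C(C4(O)C(OC(C)(C)C)=C(C(C)C)C4=O)[C@]23CCC[C@](C)(C(=O)OC2)[C@@H]3C=C1 | intermediate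
22 | dienylketene: 3-tert-butoxy-4-hydroxy-2-isopropyl-4-(C9-tricyclic dienyl)buta-1,3-dien-1-one | C1=C(C(O)=C(OC(C)(C)C)C(C(C)C)=C=O)[C@]23CCC[C@](C)(C(=O)OC2)[C@@H]3C=C1 | intermediate
23 | (4S,5R,10R)-12-tert-butoxy-11,14-dihydroxyabieta-6,8,11,13-tetraen-19,20-olide | CC(C)(C)Oc1c(C(C)C)c(O)c2c(c1O)[C@]13CCC[C@](C)(C(=O)OC1)[C@@H]3C=C2 | intermediate
24 | (4S,5R,10R)-12-tert-butoxy-11,14-dioxoabieta-6,8,12-trien-19,20-olide | CC(C)(C)OC1=C(C(C)C)C(=O)C2=C(C1=O)[C@]13CCC[C@](C)(C(=O)OC1)[C@@H]3C=C2 | intermediate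
25 | acetic anhydride | CC(=O)OC(C)=O | starting material
26 | (4S,5R,10R)-12-hydroxy-11,14-dioxoabieta-6,8,12-trien-19,20-olide | OC1=C(C(C)C)C(=O)C2=C(C1=O)[C@]13CCC[C@](C)(C(=O)OC1)[C@@H]3C=C2 | intermediate
27 | (4S,5R,10R)-12-acetoxy-11,14-dioxoabieta-6,8,12-trien-19,20-olide (CNP0596241.1) | CC(=O)OC1=C(C(C)C)C(=O)C2=C(C1=O)[C@]13CCC[C@](C)(C(=O)OC1)[C@@H]3C=C2 | target

## Step count and weak points

Total step count: 12 (11 on the main line plus step 9 for dione 20). Longest linear sequence: 11 steps (steps 1–8 and 10–12).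

The three steps most likely to fail:

Step 10 (the proposed new coupling). Divalent chromium might reduce dione 20, or the hindered dienyl chromium species might add too slowly to a ketone. The fallback uses known chemistry, sets out from 16 and comes back at 21. Stannylation of the triflate (Pd(PPh3)4, Me3SnSnMe3, LiCl, THF, 60 °C) gives the trimethylstannyl diene lactone F5. Tin–lithium exchange (MeLi, THF, −78 °C) gives the dienyllithium lactone F6, which is not isolated; the bridged, α‑quaternary lactone tolerates this at low temperature. Adding 20 at −78 °C, the standard organolithium addition to a squarate‑derived dione, gives 21.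

Step 2 (the stereo‑defining Michael addition). The facial selectivity is assigned by analogy only, the acceptor can dimerise, and the adduct may sit as a hemiacetal that is slow to reduce. The fallback sets out from 4 and comes back at 6. A cinchona squaramide‑catalysed decarboxylative Michael addition of 2-methyl-3-oxo-3-(phenylsulfanyl)propanoic acid F1 (the methylmalonic acid half thioester) to 4 gives S-phenyl (2S)-2-[(1R)-2-(methoxycarbonyl)-3-oxocyclohexyl]propanethioate F2. The pseudo‑enantiomeric catalyst is chosen for the same C5 configuration. Fukuyama reduction (Pd/C, Et3SiH, acetone) converts F2 into aldehyde 6, which is then reduced and lactonised as in step 2.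

Step 7 (regioselective oxidative lactonisation). If the neopentyl C20 alcohol is oxidised competitively, iso‑lactone 12 is regenerated. The fallback sets out from 13 and comes back at 15. Both alcohols are oxidised (TEMPO, PhI(OAc)2, MeCN–H2O) to (1R,6S)-6-[(1S)-1-carboxyethyl]-1-(3-chloropropyl)-2-(trifluoromethylsulfonyloxy)cyclohexa-2,4-diene-1-carboxylic acid F3. Ac2O closes it to (4S,4aS,8aR)-8a-(3-chloropropyl)-4-methyl-1,3-dioxo-3,4,4a,8a-tetrahydro-1H-isochromen-8-yl trifluoromethanesulfonate F4, a cyclic anhydride. NaBH4 (THF, 0 °C, then acid) attacks the carbonyl flanked by the quaternary carbon (C20), the usual site for hydride reduction of unsymmetrical cyclic anhydrides, and gives lactone 15.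

Further compounds
F1 | step 2 | 2-methyl-3-oxo-3-(phenylsulfanyl)propanoic acid | CC(C(O)=O)C(=O)Sc1ccccc1
F2 | step 2 | S-phenyl (2S)-2-[(1R)-2-(methoxycarbonyl)-3-oxocyclohexyl]propanethioate | O=C(Sc1ccccc1)[C@@H](C)[C@H]1C(C(=O)OC)C(=O)CCC1
F3 | step 7 | (1R,6S)-6-[(1S)-1-carboxyethyl]-1-(3-chloropropyl)-2-(trifluoromethylsulfonyloxy)cyclohexa-2,4-diene-1-carboxylic acid | OC(=O)[C@@H](C)[C@@H]1C=CC=C(OS(=O)(=O)C(F)(F)F)[C@@]1(C(O)=O)CCCCl
F4 | step 7 | (4S,4aS,8aR)-8a-(3-chloropropyl)-4-methyl-1,3-dioxo-3,4,4a,8a-tetrahydro-1H-isochromen-8-yl trifluoromethanesulfonate | ClCCC[C@@]12C(=O)OC(=O)[C@@H](C)[C@@H]1C=CC=C2OS(=O)(=O)C(F)(F)F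
F5 | step 10 | (1S,6S,7S)-7-methyl-2-(trimethylstannyl)-9-oxatricyclo[5.3.3.0(1,6)]trideca-2,4-dien-8-one | C1=C([Sn](C)(C)C)[C@]23CCC[C@](C)(C(=O)OC2)[C@@H]3C=C1
F6 | step 10 | [(1R,6R,7S)-7-methyl-8-oxo-9-oxatricyclo[5.3.3.0(1,6)]trideca-2,4-dien-2-yl]lithium | C1=C([Li])[C@]23CCC[C@](C)(C(=O)OC2)[C@@H]3C=C1
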